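The whole plan rests on the bond between the CH2 group beside the methyl-bearing stereocentre and C2 of the central furan (ring B). Both ends are brought in as nucleophiles: a primary alkyl pinacol boronate that already carries ring A and the stereocentre, and 1,3-di(furan-3-yl)propane, a twofold-symmetric precursor in which rings B and C are still equivalent, lithiated at its unhindered α-carbon. In one operation the furyllithium forms a boronate complex, NBS attacks the free C5 of ring B, O1 stabilises the positive charge at C2, the CH2 group shifts from boron to C2, and loss of bromide and boron restores the aromatic ring. The stereocentre comes from a sparteine-mediated lithiation–borylation.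

Key step: step 7

Assumption: (+)-sparteine and ethyl 2,4,6-tri(propan-2-yl)benzoate are taken as purchasable; ring B is numbered as in the target (O1, C2 bearing the CH2 group, C3, C4 bearing the propyl chain, C5).

Step 1
Reactants: 1 4-bromofuran-2-carbaldehyde; 2 ethyl 2-(triphenyl-λ5-phosphanylidene)propanoate
Product: 3 ethyl (2E)-3-(4-bromofuran-2-yl)-2-methylprop-2-enoate
Conditions: toluene, 80 °C
Reagents that add atoms: none
Why: Wittig olefination with a stabilised α-methyl ylide, which should give the E-trisubstituted enoate (ester trans to the furan) and leaves the C4–Br bond of the furan untouched.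

Step 2
Reactants: 4 ethyl 2,4,6-tri(propan-2-yl)benzoate; 5 allylboronic acid pinacol ester
Product: 8 4,4,5,5-tetramethyl-2-[(2S)-pent-4-en-2-yl]-1,3,2-dioxaborolane, via lithiated benzoate 6 (not isolated), via allyl boronate complex 7 (not isolated)
Conditions: s-BuLi, (+)-sparteine, Et2O, −78 °C; then 5, −78 °C → 35 °C
Reagents that add atoms: none
Why: Sparteine-mediated asymmetric lithiation–borylation, in which s-BuLi·(+)-sparteine should remove the pro-R hydrogen of the O–CH2 group to give configurationally stable 6, boron of 5 is attached with retention to give 7, and the stereospecific 1,2-metallate rearrangement (allyl shifts from boron to carbon with inversion as the hindered benzoate leaves) sets the stereocentre of 8 as S under reagent control.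

Step 3
Reactants: 8 4,4,5,5-tetramethyl-2-[(2S)-pent-4-en-2-yl]-1,3,2-dioxaborolane
Product: 10 4,4,5,5-tetramethyl-2-[(2R)-2-methylpent-4-en-1-yl]-1,3,2-dioxaborolane, via chloromethyl boronate complex 9 (not isolated)
Conditions: BrCH2Cl, n-BuLi, THF, −78 °C → rt
Reagents that add atoms: bromochloromethane, ClCBr
Why: Matteson homologation, in which (chloromethyl)lithium made in the flask adds to boron at −78 °C and on warming the secondary alkyl group migrates to the CH2 carbon with retention, so the stereocentre is carried over unchanged (the descriptor changes from S to R only through the priority rules).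

Step 4
Reactants: 10 4,4,5,5-tetramethyl-2-[(2R)-2-methylpent-4-en-1-yl]-1,3,2-dioxaborolane; 3 ethyl (2E)-3-(4-bromofuran-2-yl)-2-methylprop-2-enoate
Product: 12 ethyl (2E)-2-methyl-3-{4-[(4R)-4-methyl-5-(4,4,5,5-tetramethyl-1,3,2-dioxaborolan-2-yl)pentyl]furan-2-yl}prop-2-enoate, via B-alkyl-9-BBN adduct 11 (not isolated)
Conditions: 9-BBN (1.05 equiv), THF, 0 °C → rt; then 3, Pd(dppf)Cl2, K3PO4 (3 M aq), DMF, 50 °C
Reagents that add atoms: none
Why: Anti-Markovnikov hydroboration of the terminal alkene followed by B-alkyl Suzuki–Miyaura coupling at the C4–Br bond of 3, in which only the B-alkyl-9-BBN unit transmetalates while the primary pinacol boronate stays intact under these mild aqueous conditions.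

Step 5
Reactants: 13 3-bromofuran; 5 allylboronic acid pinacol ester
Product: 14 3-(prop-2-en-1-yl)furan
Conditions: Pd(PPh3)4, CsF, THF, 65 °C
Reagents that add atoms: none
Why: Suzuki–Miyaura allylation of the heteroaryl bromide, in which fluoride activates the allylboronate and the unsubstituted allyl group raises no regiochemical question.

Step 6
Reactants: 14 3-(prop-2-en-1-yl)furan; 13 3-bromofuran
Product: 16 1,3-di(furan-3-yl)propane, via B-alkyl-9-BBN adduct 15 (not isolated)
Conditions: 9-BBN, THF, rt; then 13, Pd(dppf)Cl2, K3PO4 (3 M aq), DMF, 60 °C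
Reagents that add atoms: none
Why: Anti-Markovnikov hydroboration with 9-BBN and B-alkyl Suzuki–Miyaura coupling with a second molecule of 3-bromofuran should give the twofold-symmetric bis-furan with both rings attached through their β-carbons.

Step 7
Reactants: 16 1,3-di(furan-3-yl)propane; 12 ethyl (2E)-2-methyl-3-{4-[(4R)-4-methyl-5-(4,4,5,5-tetramethyl-1,3,2-dioxaborolan-2-yl)pentyl]furan-2-yl}prop-2-enoate
Product: 19 ethyl (2E)-3-{4-[(4S)-5-{4-[3-(furan-3-yl)propyl]furan-2-yl}-4-methylpentyl]furan-2-yl}-2-methylprop-2-enoate, via furyllithium 17 (not isolated), via furyl boronate complex 18 (not isolated)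
Conditions: 16 (3 equiv), LiTMP (1.15 equiv, from 2,2,6,6-tetramethylpiperidine and n-BuLi), THF, −78 → 0 °C; added to 12 (1 equiv) in THF, −78 °C; NBS (1.2 equiv), THF, −78 °C → rt; aq Na2S2O3
Reagents that add atoms: none
Why: The hindered amide base should remove the α-hydrogen remote from the chain on one ring of 16 (C2 of ring B; the other α-hydrogen at C5 is flanked by the C4 chain), and because both rings of 16 are equivalent an excess of 16 is all that is needed to keep the lithiation single. Furyllithium 17 is trapped at boron of 12 at −78 °C faster than it adds to the hindered, conjugated ester and gives boronate complex 18, in which ring B is an anionic, very electron-rich furan. NBS should therefore brominate ring B of 18 at the free C5 in preference to the neutral rings A and C; the positive charge that develops at C2 is stabilised by O1 and is quenched by a 1,2-shift of the CH2 group from boron to C2, after which loss of bromide from C5 and of the boryl group from C2 restores the aromatic ring. The closest known reaction type is the electrophile-triggered 1,2-metallate rearrangement of heteroaryl boronate complexes, the aromatic counterpart of the Zweifel olefination, which unites two nucleophilic carbons under oxidation by NBS without a transition metal. No ring is closed and no stereocentre is formed: the existing stereocentre is β to boron, takes no part in the migration and is carried through unchanged. The step needs site selectivity in the deprotonation (C2 over C5, secured by the C4 chain and the bulk of the base) and chemoselectivity of NBS (secured by the negative charge of 18, the stoichiometry and the low temperature).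

Step 8
Reactants: 19 ethyl (2E)-3-{4-[(4S)-5-{4-[3-(furan-3-yl)propyl]furan-2-yl}-4-methylpentyl]furan-2-yl}-2-methylprop-2-enoate
Product: 20 (2E)-3-{4-[(4S)-5-{4-[3-(furan-3-yl)propyl]furan-2-yl}-4-methylpentyl]furan-2-yl}-2-methylprop-2-enoic acid
Conditions: LiOH·H2O, THF/MeOH/H2O, rt; then 1 M HCl, 0 °C, to pH 3–4
Reagents that add atoms: lithium hydroxide, [Li+].[OH-]
Why: Saponification of the ethyl ester by acyl–oxygen cleavage under mild base, which the three furan rings, the E-alkene and the remote stereocentre should tolerate, followed by cold, brief acidification to free the acid.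

Compound list
1 | 4-bromofuran-2-carbaldehyde | O=Cc1cc(Br)co1 | starting material
2 | ethyl 2-(triphenyl-λ5-phosphanylidene)propanoate | CCOC(=O)C(C)=P(c1ccccc1)(c1ccccc1)c1ccccc1 | starting material
3 | ethyl (2E)-3-(4-bromofuran-2-yl)-2-methylprop-2-enoate | CCOC(=O)/C(C)=C/c1cc(Br)co1 | intermediate
4 | ethyl 2,4,6-tri(propan-2-yl)benzoate | CCOC(=O)c1c(C(C)C)cc(C(C)C)cc1C(C)C | starting material
5 | allylboronic acid pinacol ester (4,4,5,5-tetramethyl-2-(prop-2-en-1-yl)-1,3,2-dioxaborolane) | C=CCB1OC(C)(C)C(C)(C)O1 | starting material
6 | (1R)-1-lithioethyl 2,4,6-tri(propan-2-yl)benzoate (sparteine-bound, formed in the flask) | C[C@@H]([Li])OC(=O)c1c(C(C)C)cc(C(C)C)cc1C(C)C | intermediate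
7 | lithium (prop-2-en-1-yl)[(1R)-1-{[2,4,6-tri(propan-2-yl)benzoyl]oxy}ethyl](pinacolato)borate (formed in the flask) | C[C@@H]([B-]1(CC=C)OC(C)(C)C(C)(C)O1)OC(=O)c1c(C(C)C)cc(C(C)C)cc1C(C)C.[Li+] | intermediate
8 | 4,4,5,5-tetramethyl-2-[(2S)-pent-4-en-2-yl]-1,3,2-dioxaborolane | C=CC[C@H](C)B1OC(C)(C)C(C)(C)O1 | intermediate
9 | lithium (chloromethyl)[(2S)-pent-4-en-2-yl](pinacolato)borate (formed in the flask) | [Li+].C=CC[C@H](C)[B-]1(CCl)OC(C)(C)C(C)(C)O1 | intermediate
10 | 4,4,5,5-tetramethyl-2-[(2R)-2-methylpent-4-en-1-yl]-1,3,2-dioxaborolane | C=CC[C@H](C)CB1OC(C)(C)C(C)(C)O1 | intermediate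
11 | 9-[(4R)-4-methyl-5-(4,4,5,5-tetramethyl-1,3,2-dioxaborolan-2-yl)pentyl]-9-borabicyclo[3.3.1]nonane (formed in the flask) | B1(CCC[C@H](C)CB2OC(C)(C)C(C)(C)O2)C2CCCC1CCC2 | intermediate
12 | ethyl (2E)-2-methyl-3-{4-[(4R)-4-methyl-5-(4,4,5,5-tetramethyl-1,3,2-dioxaborolan-2-yl)pentyl]furan-2-yl}prop-2-enoate | CCOC(=O)/C(C)=C/c1cc(CCC[C@H](C)CB2OC(C)(C)C(C)(C)O2)co1 | intermediate
13 | 3-bromofuran | Brc1ccoc1 | starting material
14 | 3-(prop-2-en-1-yl)furan | C=CCc1ccoc1 | intermediate
15 | 9-[3-(furan-3-yl)propyl]-9-borabicyclo[3.3.1]nonane (formed in the flask) | B1(CCCc2ccoc2)C2CCCC1CCC2 | intermediate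
16 | 1,3-di(furan-3-yl)propane | c1cc(CCCc2ccoc2)co1 | intermediate
17 | {4-[3-(furan-3-yl)propyl]furan-2-yl}lithium (formed in the flask) | [Li]c1cc(CCCc2ccoc2)co1 | intermediate
18 | lithium {(2R)-5-[5-((1E)-3-ethoxy-2-methyl-3-oxoprop-1-en-1-yl)furan-3-yl]-2-methylpentyl}{4-[3-(furan-3-yl)propyl]furan-2-yl}(pinacolato)borate (formed in the flask) | [Li+].CCOC(=O)/C(C)=C/c1cc(CCC[C@H](C)C[B-]2(c3cc(CCCc4ccoc4)co3)OC(C)(C)C(C)(C)O2)co1 | intermediate
19 | ethyl (2E)-3-{4-[(4S)-5-{4-[3-(furan-3-yl)propyl]furan-2-yl}-4-methylpentyl]furan-2-yl}-2-methylprop-2-enoate | CCOC(=O)/C(C)=C/c1cc(CCC[C@H](C)Cc2cc(CCCc3ccoc3)co2)co1 | intermediate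
20 | (2E)-3-{4-[(4S)-5-{4-[3-(furan-3-yl)propyl]furan-2-yl}-4-methylpentyl]furan-2-yl}-2-methylprop-2-enoic acid | C/C(=C\c1cc(CCC[C@H](C)Cc2cc(CCCc3ccoc3)co2)co1)C(=O)O | target

Total step count: 8. Longest linear sequence: 5 steps (steps 2, 3, 4, 7, 8).

Steps most likely to fail

Step 7. The deprotonation of 16 may be incomplete, may occur at the flanked α-position or twice. The furyllithium may add to the ester, and NBS may brominate the neutral furan rings instead of the boronate. The fallback replaces the oxidative union by a palladium-catalysed B-alkyl Suzuki–Miyaura coupling; it sets out from 16 and 12 and comes back at 19. Iridium-catalysed C–H borylation of 16 (used in excess) with [Ir(OMe)(cod)]2, 4,4'-di-tert-butyl-2,2'-bipyridine and B2pin2 in THF is under steric control and should place boron on the unhindered α-carbon, giving 2-{4-[3-(furan-3-yl)propyl]furan-2-yl}-4,4,5,5-tetramethyl-1,3,2-dioxaborolane F1. Bromodeboronation with CuBr2 in MeOH/H2O converts it into 2-bromo-4-[3-(furan-3-yl)propyl]furan F2. Boronate 12 is converted with KHF2 in MeOH/H2O into potassium trifluoro{(2R)-5-[5-((1E)-3-ethoxy-2-methyl-3-oxoprop-1-en-1-yl)furan-3-yl]-2-methylpentyl}borate F3. Coupling of F3 with F2 (Pd(OAc)2, RuPhos, K2CO3, toluene/H2O, 80 °C) should then give 19.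

Step 2. The enantiotopic hydrogens may not be fully discriminated, and the minor enantiomer cannot be removed later. The 1,2-migration may also be sluggish, or the lithiated benzoate may deprotonate the allylboronate. The fallback sets the stereocentre by auxiliary-controlled enolate alkylation. It consumes no compound of the route: it sets out from purchased (4R)-4-benzyl-3-propanoyl-1,3-oxazolidin-2-one (CCC(=O)N1C(=O)OC[C@H]1Cc1ccccc1) and comes back at 10, replacing steps 2 and 3. Evans alkylation (NaHMDS, allyl iodide, THF, −78 °C), in which the benzyl group shields one face of the chelated Z-enolate, should give (4R)-4-benzyl-3-[(2S)-2-methylpent-4-enoyl]-1,3-oxazolidin-2-one F4 as a diastereomer that can be purified. Reductive removal of the auxiliary with LiBH4 in THF/H2O gives (2S)-2-methylpent-4-en-1-ol F5. An Appel reaction (I2, PPh3, imidazole, CH2Cl2) gives (4S)-5-iodo-4-methylpent-1-ene F6. Copper-catalysed borylation of the primary iodide (CuI, PPh3, LiOMe, B2pin2, DMF, rt) then gives 10.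

Step 5. Palladium hydride species may move the allyl double bond into conjugation with the furan, and the low-boiling product may be lost on isolation. The fallback is a polar organolithium alkylation without palladium; it sets out from 13 and comes back at 14. Bromine–lithium exchange of 13 with n-BuLi in THF at −78 °C gives 3-furyllithium, which is kept at −78 °C to avoid migration of lithium to the α-position and is alkylated with allyl bromide. The THF solution of 14 is carried directly into step 6; no new compound arises (F0).

Further compounds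
F1 | step 7 | 2-{4-[3-(furan-3-yl)propyl]furan-2-yl}-4,4,5,5-tetramethyl-1,3,2-dioxaborolane | CC1(C)OB(c2cc(CCCc3ccoc3)co2)OC1(C)C
F2 | step 7 | 2-bromo-4-[3-(furan-3-yl)propyl]furan | Brc1cc(CCCc2ccoc2)co1
F3 | step 7 | potassium trifluoro{(2R)-5-[5-((1E)-3-ethoxy-2-methyl-3-oxoprop-1-en-1-yl)furan-3-yl]-2-methylpentyl}borate | CCOC(=O)/C(C)=C/c1cc(CCC[C@H](C)C[B-](F)(F)F)co1.[K+]
F4 | step 2 | (4R)-4-benzyl-3-[(2S)-2-methylpent-4-enoyl]-1,3-oxazolidin-2-one | C=CC[C@H](C)C(=O)N1C(=O)OC[C@H]1Cc1ccccc1
F5 | step 2 | (2S)-2-methylpent-4-en-1-ol | C=CC[C@H](C)CO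
F6 | step 2 | (4S)-5-iodo-4-methylpent-1-ene | C=CC[C@H](C)CI
F0 | step 5 | none | none
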